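**Strategy**

Ring A is built, not substituted. Its C2 and C6 oxygens sit meta to each other across C1, the resorcinol monoether pattern that a vinylketene and an ynol ether give on benzannulation. Ring B is therefore joined through its phenolic oxygen to an sp carbon early, as an aryl ynol ether whose other alkyne carbon carries the future C1 as a PMB-protected CH2OH. A diazo enone from (S)-leucic acid supplies C2 to C5 and the finished (S)-carbinol. Irradiating and heating the two together should close ring A with all four substituents and the crowded diaryl ether in one operation; O-methylation, benzylic oxidation and one acidic deprotection then complete the synthesis.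

Key step: step 12

Remark: ring A is numbered C1 (CO2H), C2 (OMe), C3 (side chain), C4, C5, C6 (O-aryl); 2-hydroxy-3-methoxy-5-methylbenzaldehyde and (S)-2-hydroxy-4-methylpentanoic acid are taken as catalogue chemicals, the latter having the configuration of L-leucine (from which it is otherwise available by nitrous acid deamination with retention), which is the (S) configuration the target requires.

Abbreviations: TBS = tert-butyldimethylsilyl, MOM = methoxymethyl, PMB = 4-methoxybenzyl.

**Ring B arm**

Step 1
Reactants: 1 2-hydroxy-3-methoxy-5-methylbenzaldehyde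
Product: 2 2,3-dihydroxy-5-methylbenzaldehyde
Conditions: BBr3 (1.5 equiv), CH2Cl2, −78 °C → rt; H2O
Reagents that add atoms: none
Why: BBr3 demethylation (Lewis acid cleavage of an aryl methyl ether) is routine for ortho-vanillin-type aldehydes and delivers the ring B catechol aldehyde with its substitution pattern already fixed by the starting material.

Step 2
Reactants: 2 2,3-dihydroxy-5-methylbenzaldehyde
Product: 3 2-hydroxy-3-(methoxymethoxy)-5-methylbenzaldehyde
Conditions: NaH (2.2 equiv), DMF, 0 °C; MOMCl (1.0 equiv), 0 °C → rt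
Reagents that add atoms: chloromethyl methyl ether, COCCl
Why: In the disodium salt the C3 phenoxide is the more nucleophilic oxygen because the C2 phenoxide is delocalised into and chelated by the formyl group, so a Williamson alkylation with one equivalent of MOMCl should protect O3 only and leave the C2 hydroxyl free for step 3.

Step 3
Reactants: 3 2-hydroxy-3-(methoxymethoxy)-5-methylbenzaldehyde; 4 trichloroethylene
Product: 5 2-[(E)-1,2-dichloroethenyloxy]-3-(methoxymethoxy)-5-methylbenzaldehyde
Conditions: Cl2C=CHCl (2 equiv), K2CO3, DMF, 70 °C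
Reagents that add atoms: trichloroethylene (4), ClC=C(Cl)Cl
Why: K2CO3 dehydrochlorinates trichloroethylene to dichloroacetylene and the phenoxide adds to it in anti fashion (nucleophilic addition to a haloalkyne), which should bond the doubly flanked ring B oxygen to an unhindered carbon and give the (E)-dichlorovinyl ether.

Step 4
Reactants: 5 dichlorovinyl ether aldehyde
Product: 6 2-{2-[(E)-1,2-dichloroethenyloxy]-3-(methoxymethoxy)-5-methylphenyl}-1,3-dioxolane
Conditions: Me3SiOCH2CH2OSiMe3, Me3SiOTf (cat.), CH2Cl2, −78 → −20 °C; pyridine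
Reagents that add atoms: 1,2-bis(trimethylsilyloxy)ethane, C[Si](C)(C)OCCO[Si](C)(C)C
Why: Noyori acetalisation runs under aprotic conditions at low temperature, so the aldehyde should be masked as the dioxolane (needed against n-BuLi in step 5 and against chlorite in step 15) while the MOM ether and the electron-poor dichlorovinyl ether stay intact.

Step 5
Reactants: 6 dichlorovinyl ether acetal; 7 formaldehyde (used as paraformaldehyde)
Product: 10 3-[2-(1,3-dioxolan-2-yl)-6-(methoxymethoxy)-4-methylphenoxy]prop-2-yn-1-ol, via chloroalkynyl ether 8 (not isolated), via lithium aryloxyacetylide 9 (not isolated)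
Conditions: n-BuLi (2.3 equiv), THF, −78 °C; (CH2O)n, −78 °C → rt; aq. NH4Cl
Reagents that add atoms: formaldehyde (7), C=O
Why: Dehydrochlorination followed by chlorine–lithium exchange is the standard route from 1,2-dichlorovinyl ethers to lithium alkoxy- and aryloxyacetylides, and 1,2-addition of the acetylide to formaldehyde should attach the future C1 carbon, the acetal and the MOM ether being inert to n-BuLi at −78 °C.

Step 6
Reactants: 10 aryloxy propargylic alcohol
Product: 11 2-{2-[3-(4-methoxybenzyloxy)prop-1-yn-1-yloxy]-3-(methoxymethoxy)-5-methylphenyl}-1,3-dioxolane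
Conditions: NaH, 4-MeOC6H4CH2Cl, Bu4NI (cat.), THF/DMF, 0 °C → rt
Reagents that add atoms: 4-methoxybenzyl chloride, COc1ccc(CCl)cc1
Why: Williamson etherification under basic conditions caps the hydroxyl, which would otherwise add to the ketene in step 12, without exposing the acid-sensitive ynol ether to acid, and the PMB group can later be removed oxidatively in the presence of every other protecting group.

**Diazo enone arm**

Step 7
Reactants: 12 (S)-2-hydroxy-4-methylpentanoic acid
Product: 13 methyl (S)-2-hydroxy-4-methylpentanoate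
Conditions: MeOH, H2SO4 (cat.), reflux
Reagents that add atoms: methanol, CO
Why: Fischer esterification does not involve the bonds of the stereocentre, so the (S) configuration taken from the chiral pool should be carried over unchanged.

Step 8
Reactants: 13 methyl (S)-2-hydroxy-4-methylpentanoate
Product: 14 methyl (S)-2-(tert-butyldimethylsilyloxy)-4-methylpentanoate
Conditions: t-BuMe2SiCl, imidazole, DMF, rt
Reagents that add atoms: tert-butyldimethylsilyl chloride, CC(C)(C)[Si](C)(C)Cl
Why: Imidazole-promoted silylation of the secondary alcohol is too weakly basic to enolise the ester and installs an ether that should survive the reduction, the olefination, the enolate chemistry, light and heat.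

Step 9
Reactants: 14 silyloxy ester
Product: 15 (S)-2-(tert-butyldimethylsilyloxy)-4-methylpentanal
Conditions: i-Bu2AlH (1.1 equiv), CH2Cl2, −78 °C; MeOH, then aq. potassium sodium tartrate
Reagents that add atoms: none
Why: Partial ester reduction with i-Bu2AlH works well for α-silyloxy esters because the tetrahedral aluminium hemiacetal persists at −78 °C, and the aldehyde, freed only on work-up, is used at once so that the α-stereocentre does not epimerise.

Step 10
Reactants: 15 silyloxy aldehyde; 16 1-(triphenylphosphoranylidene)propan-2-one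
Product: 17 (S,E)-5-(tert-butyldimethylsilyloxy)-7-methyloct-3-en-2-one
Conditions: CH2Cl2, rt → 40 °C
Reagents that add atoms: 1-(triphenylphosphoranylidene)propan-2-one (16), CC(=O)C=P(c1ccccc1)(c1ccccc1)c1ccccc1
Why: Wittig olefination with a stabilised, non-basic acyl ylide should give the (E)-enone without epimerising the α-silyloxy aldehyde.

Step 11
Reactants: 17 silyloxy enone
Product: 19 (S,E)-5-(tert-butyldimethylsilyloxy)-1-diazo-7-methyloct-3-en-2-one, via trifluoroacetyl diketone 18 (not isolated)
Conditions: LiN(SiMe3)2, THF, −78 °C; CF3CO2CH2CF3; aq. HCl wash, crude 18 carried on unpurified; then 4-AcNHC6H4SO2N3, Et3N, H2O (1 equiv), MeCN, rt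
Reagents that add atoms: 4-acetamidobenzenesulfonyl azide, CC(=O)Nc1ccc(cc1)S(=O)(=O)N=[N+]=[N-]
Why: In this detrifluoroacetylative diazo transfer the kinetic methyl-side enolate is trifluoroacetylated and the activated 1,3-diketone accepts the diazo group from the sulfonyl azide while the trifluoroacetyl group leaves as the acyl sulfonamide, a sequence suited to base-sensitive α'-diazo enones that leaves the allylic stereocentre alone.

**Key step and endgame**

Step 12
Reactants: 19 diazo enone; 11 ring B aryl ynol ether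
Product: 24 6-[(1S)-1-(tert-butyldimethylsilyloxy)-3-methylbutyl]-3-[2-(1,3-dioxolan-2-yl)-6-(methoxymethoxy)-4-methylphenoxy]-2-[(4-methoxybenzyloxy)methyl]phenol, via vinylketene 20 (not isolated), via vinylcyclobutenone 21 (not isolated), via dienylketene 22 (not isolated), via cyclohexadienone 23 (not isolated)
Conditions: 19 (1.0 equiv), 11 (1.3 equiv), hν (Pyrex-filtered medium-pressure Hg lamp, λ > 300 nm), CH2Cl2, rt; then PhMe, 100 °C
Reagents that add atoms: none
Why: Light triggers a Wolff rearrangement of 19 in which the alkenyl group shifts to the diazo carbon (C4–C5) to give vinylketene 20, whose ketene C=C adds [2+2] to the electron-rich alkyne of 11 to give cyclobutenone 21 (C1–C2 and C5–C6); heating opens 21 by a four-electron electrocyclic reaction to dienylketene 22, which cyclises (C2–C3) to dienone 23 and tautomerises to phenol 24. The closest known reaction is the Danheiser benzannulation of α-diazo enones with alkoxy- and silyloxyalkynes. Ring A is closed by a thermal six-electron disrotatory electrocyclisation of the ketene-containing triene 22. No stereocentre is created, since the sp3 centres of 21 and 23 vanish on aromatisation and the silyloxy-bearing carbon, never part of the reacting π system, keeps its (S) configuration. The step needs regioselectivity in the [2+2] event, and this is secured by the polarisation of the ynol ether, whose carbon β to oxygen (bearing CH2OPMB) is the nucleophilic one and attacks the ketene carbonyl carbon, so the aryloxy group ends meta to the new hydroxyl. An aryl ynol ether has no path for the retro-ene loss of alkene that limits alkyl ynol ethers on heating, and light above 300 nm should spare the aryl ether chromophores.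

Step 13
Reactants: 24 benzannulated phenol
Product: 25 2-{2-[4-[(1S)-1-(tert-butyldimethylsilyloxy)-3-methylbutyl]-3-methoxy-2-[(4-methoxybenzyloxy)methyl]phenoxy]-3-(methoxymethoxy)-5-methylphenyl}-1,3-dioxolane
Conditions: MeI, K2CO3, DMF, rt
Reagents that add atoms: iodomethane, CI
Why: Williamson O-methylation of the phenoxide should be clean although the oxygen is flanked on both sides, migration of the neighbouring silyl group to the less basic phenoxide being thermodynamically disfavoured, and capping the phenol also closes the ortho-quinone methide pathway that could endanger the benzylic stereocentre.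

Step 14
Reactants: 25 ring A methyl ether
Product: 26 [3-[(1S)-1-(tert-butyldimethylsilyloxy)-3-methylbutyl]-6-[2-(1,3-dioxolan-2-yl)-6-(methoxymethoxy)-4-methylphenoxy]-2-methoxyphenyl]methanol
Conditions: DDQ (1.3 equiv), CH2Cl2/aq. NaH2PO4–Na2HPO4 buffer (pH 7), 0 °C → rt
Reagents that add atoms: none
Why: Oxidative PMB cleavage by DDQ (hydride abstraction from the anisyl CH2 and hydrolysis of the oxocarbenium ion) is orthogonal to the silyl ether, the MOM ether and the dioxolane, and any over-oxidation to aldehyde 27 would only anticipate step 15.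

Step 15
Reactants: 26 ring A benzylic alcohol
Product: 28 3-[(1S)-1-(tert-butyldimethylsilyloxy)-3-methylbutyl]-6-[2-(1,3-dioxolan-2-yl)-6-(methoxymethoxy)-4-methylphenoxy]-2-methoxybenzoic acid, via ring A benzaldehyde 27 (not isolated)
Conditions: TEMPO (cat.), NaClO2 (2 equiv), NaOCl (cat.), MeCN/aq. NaH2PO4–Na2HPO4 buffer (pH 6.7), 35 °C
Reagents that add atoms: sodium chlorite, [Na+].[O-]Cl=O
Why: In this Anelli-type oxidation with chlorite as terminal oxidant the oxoammonium ion takes the alcohol to aldehyde 27 and chlorite takes 27 to the acid (Pinnick-type step), and the near-neutral buffer should keep the dioxolane closed, so that the ring B aldehyde stays hidden from chlorite, and spare the MOM and silyl ethers.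

Step 16
Reactants: 28 protected acid
Product: 29 6-(2-formyl-6-hydroxy-4-methylphenoxy)-3-[(1S)-1-hydroxy-3-methylbutyl]-2-methoxybenzoic acid (tenellic acid B)
Conditions: 3 M aq. HCl/THF (1:3), rt → 40 °C
Reagents that add atoms: water, O
Why: Acid hydrolysis should remove the dioxolane, the silyl ether and the aryl MOM ether in one operation, and the benzylic carbinol should keep its (S) configuration because ionisation is discouraged by the meta carboxyl group and by the ortho methoxy group, which is twisted out of conjugation.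

**Compound list**

1 | 2-hydroxy-3-methoxy-5-methylbenzaldehyde | COc1cc(C)cc(C=O)c1O | starting material
2 | 2,3-dihydroxy-5-methylbenzaldehyde | Cc1cc(O)c(O)c(C=O)c1 | intermediate
3 | 2-hydroxy-3-(methoxymethoxy)-5-methylbenzaldehyde | COCOc1cc(C)cc(C=O)c1O | intermediate
4 | trichloroethylene | ClC=C(Cl)Cl | starting material
5 | 2-[(E)-1,2-dichloroethenyloxy]-3-(methoxymethoxy)-5-methylbenzaldehyde | COCOc1cc(C)cc(C=O)c1O/C(Cl)=C\Cl | intermediate
6 | 2-{2-[(E)-1,2-dichloroethenyloxy]-3-(methoxymethoxy)-5-methylphenyl}-1,3-dioxolane | COCOc1cc(C)cc(C2OCCO2)c1O/C(Cl)=C\Cl | intermediate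
7 | formaldehyde (used as paraformaldehyde) | C=O | starting material
8 | 2-[2-(chloroethynyloxy)-3-(methoxymethoxy)-5-methylphenyl]-1,3-dioxolane | COCOc1cc(C)cc(C2OCCO2)c1OC#CCl | intermediate
9 | {[2-(1,3-dioxolan-2-yl)-6-(methoxymethoxy)-4-methylphenoxy]ethynyl}lithium | COCOc1cc(C)cc(C2OCCO2)c1OC#C[Li] | intermediate
10 | 3-[2-(1,3-dioxolan-2-yl)-6-(methoxymethoxy)-4-methylphenoxy]prop-2-yn-1-ol | COCOc1cc(C)cc(C2OCCO2)c1OC#CCO | intermediate
11 | 2-{2-[3-(4-methoxybenzyloxy)prop-1-yn-1-yloxy]-3-(methoxymethoxy)-5-methylphenyl}-1,3-dioxolane | COCOc1cc(C)cc(C2OCCO2)c1OC#CCOCc1ccc(OC)cc1 | intermediate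
12 | (S)-2-hydroxy-4-methylpentanoic acid | OC(=O)[C@@H](O)CC(C)C | starting material
13 | methyl (S)-2-hydroxy-4-methylpentanoate | COC(=O)[C@@H](O)CC(C)C | intermediate
14 | methyl (S)-2-(tert-butyldimethylsilyloxy)-4-methylpentanoate | COC(=O)[C@@H](O[Si](C)(C)C(C)(C)C)CC(C)C | intermediate
15 | (S)-2-(tert-butyldimethylsilyloxy)-4-methylpentanal | O=C[C@@H](O[Si](C)(C)C(C)(C)C)CC(C)C | intermediate
16 | 1-(triphenylphosphoranylidene)propan-2-one | CC(=O)C=P(c1ccccc1)(c1ccccc1)c1ccccc1 | starting material
17 | (S,E)-5-(tert-butyldimethylsilyloxy)-7-methyloct-3-en-2-one | CC(=O)/C=C/[C@@H](O[Si](C)(C)C(C)(C)C)CC(C)C | intermediate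
18 | (S,E)-7-(tert-butyldimethylsilyloxy)-1,1,1-trifluoro-9-methyldec-5-ene-2,4-dione | FC(F)(F)C(=O)CC(=O)/C=C/[C@@H](O[Si](C)(C)C(C)(C)C)CC(C)C | intermediate
19 | (S,E)-5-(tert-butyldimethylsilyloxy)-1-diazo-7-methyloct-3-en-2-one | [N-]=[N+]=CC(=O)/C=C/[C@@H](O[Si](C)(C)C(C)(C)C)CC(C)C | intermediate
20 | (S,E)-5-(tert-butyldimethylsilyloxy)-7-methylocta-1,3-dien-1-one (vinylketene) | O=C=C/C=C/[C@@H](O[Si](C)(C)C(C)(C)C)CC(C)C | intermediate
21 | 4-[(1E,3S)-3-(tert-butyldimethylsilyloxy)-5-methylhex-1-en-1-yl]-3-[2-(1,3-dioxolan-2-yl)-6-(methoxymethoxy)-4-methylphenoxy]-2-[(4-methoxybenzyloxy)methyl]cyclobut-2-en-1-one (both C4 epimers) | O=C1C(COCc2ccc(OC)cc2)=C(Oc2c(OCOC)cc(C)cc2C2OCCO2)C1/C=C/[C@@H](O[Si](C)(C)C(C)(C)C)CC(C)C | intermediate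
22 | (7S)-7-(tert-butyldimethylsilyloxy)-3-[2-(1,3-dioxolan-2-yl)-6-(methoxymethoxy)-4-methylphenoxy]-2-[(4-methoxybenzyloxy)methyl]-9-methyldeca-1,3,5-trien-1-one, C2 and C5 cis across C3=C4, C5=C6 trans (dienylketene) | O=C=C(COCc1ccc(OC)cc1)/C(Oc1c(OCOC)cc(C)cc1C1OCCO1)=C\C=C\[C@@H](O[Si](C)(C)C(C)(C)C)CC(C)C | intermediate
23 | 6-[(1S)-1-(tert-butyldimethylsilyloxy)-3-methylbutyl]-3-[2-(1,3-dioxolan-2-yl)-6-(methoxymethoxy)-4-methylphenoxy]-2-[(4-methoxybenzyloxy)methyl]cyclohexa-2,4-dien-1-one (both C6 epimers) | O=C1C(COCc2ccc(OC)cc2)=C(Oc2c(OCOC)cc(C)cc2C2OCCO2)C=CC1[C@@H](O[Si](C)(C)C(C)(C)C)CC(C)C | intermediate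
24 | 6-[(1S)-1-(tert-butyldimethylsilyloxy)-3-methylbutyl]-3-[2-(1,3-dioxolan-2-yl)-6-(methoxymethoxy)-4-methylphenoxy]-2-[(4-methoxybenzyloxy)methyl]phenol | Oc1c([C@@H](O[Si](C)(C)C(C)(C)C)CC(C)C)ccc(Oc2c(OCOC)cc(C)cc2C2OCCO2)c1COCc1ccc(OC)cc1 | intermediate
25 | 2-{2-[4-[(1S)-1-(tert-butyldimethylsilyloxy)-3-methylbutyl]-3-methoxy-2-[(4-methoxybenzyloxy)methyl]phenoxy]-3-(methoxymethoxy)-5-methylphenyl}-1,3-dioxolane | COc1c([C@@H](O[Si](C)(C)C(C)(C)C)CC(C)C)ccc(Oc2c(OCOC)cc(C)cc2C2OCCO2)c1COCc1ccc(OC)cc1 | intermediate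
26 | [3-[(1S)-1-(tert-butyldimethylsilyloxy)-3-methylbutyl]-6-[2-(1,3-dioxolan-2-yl)-6-(methoxymethoxy)-4-methylphenoxy]-2-methoxyphenyl]methanol | COc1c([C@@H](O[Si](C)(C)C(C)(C)C)CC(C)C)ccc(Oc2c(OCOC)cc(C)cc2C2OCCO2)c1CO | intermediate
27 | 3-[(1S)-1-(tert-butyldimethylsilyloxy)-3-methylbutyl]-6-[2-(1,3-dioxolan-2-yl)-6-(methoxymethoxy)-4-methylphenoxy]-2-methoxybenzaldehyde | COc1c([C@@H](O[Si](C)(C)C(C)(C)C)CC(C)C)ccc(Oc2c(OCOC)cc(C)cc2C2OCCO2)c1C=O | intermediate
28 | 3-[(1S)-1-(tert-butyldimethylsilyloxy)-3-methylbutyl]-6-[2-(1,3-dioxolan-2-yl)-6-(methoxymethoxy)-4-methylphenoxy]-2-methoxybenzoic acid | COc1c([C@@H](O[Si](C)(C)C(C)(C)C)CC(C)C)ccc(Oc2c(OCOC)cc(C)cc2C2OCCO2)c1C(=O)O | intermediate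
29 | 6-(2-formyl-6-hydroxy-4-methylphenoxy)-3-[(1S)-1-hydroxy-3-methylbutyl]-2-methoxybenzoic acid (tenellic acid B) | COc1c([C@@H](O)CC(C)C)ccc(Oc2c(O)cc(C)cc2C=O)c1C(=O)O | target

**Step count**

Total step count: 16.
Longest linear sequence: 11 steps (steps 1–6, then 12–16, from 1 to 29); the diazo enone arm contributes steps 7–11.

**Steps most likely to fail**

Step 12. Capture of vinylketene 20 by the aryloxyalkyne may be slower than with alkoxy- or silyloxyalkynes, so that ketene dimerisation and O-acylation of the product phenol by 20 take over; absorption of light by the aryl ethers may also slow the Wolff step. The fallback sets out from 19 and comes back at 25; it gives up the early aryl–oxygen bond, uses the fully precedented silyloxyalkyne and forms the diaryl ether afterwards by SNAr. Propargyl alcohol is protected (NaH, PMBCl) as 1-methoxy-4-[(prop-2-yn-1-yloxy)methyl]benzene F1. Its lithium acetylide is oxidised with t-BuOOLi to the ynolate and silylated on oxygen with i-Pr3SiOTf to give 1-methoxy-4-{[3-(triisopropylsilyloxy)prop-2-yn-1-yl]oxymethyl}benzene F2. Irradiation and heating of 19 with F2 as in step 12 should give 6-[(1S)-1-(tert-butyldimethylsilyloxy)-3-methylbutyl]-2-[(4-methoxybenzyloxy)methyl]-3-(triisopropylsilyloxy)phenol F3. MeI/K2CO3 then gives the methyl ether tert-butyl{(1S)-1-[2-methoxy-3-[(4-methoxybenzyloxy)methyl]-4-(triisopropylsilyloxy)phenyl]-3-methylbutoxy}dimethylsilane F4, and Bu4NF (1 equiv, THF, 0 °C) cleaves only the aryl silyl ether to give 3-methoxy-4-[(1S)-1-(tert-butyldimethylsilyloxy)-3-methylbutyl]-2-[(4-methoxybenzyloxy)methyl]phenol F5. For ring B, 2-fluoro-5-methylphenol is converted (MOMCl, i-Pr2NEt) into 1-fluoro-2-(methoxymethoxy)-4-methylbenzene F6, which is metalated next to fluorine under acidity control (n-BuLi/KOt-Bu, THF, −75 °C) and formylated with DMF to give 2-fluoro-3-(methoxymethoxy)-5-methylbenzaldehyde F7. SNAr of the potassium salt of F5 on F7 (K2CO3, DMF, 100 °C), activated by the ortho formyl group, should give 2-{4-[(1S)-1-(tert-butyldimethylsilyloxy)-3-methylbutyl]-3-methoxy-2-[(4-methoxybenzyloxy)methyl]phenoxy}-3-(methoxymethoxy)-5-methylbenzaldehyde F8, and acetalisation under the conditions of step 4 returns to 25.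

Step 5. Lithium acetylide 9 may decay (loss of aryloxide, oligomerisation) while the heterogeneous paraformaldehyde depolymerises on warming. The fallback sets out from 6 and comes back at 10; it replaces hydroxymethylation by acylation and reduction. Acetylide 9 is generated as before but trapped at −78 °C with methyl chloroformate to give methyl 3-[2-(1,3-dioxolan-2-yl)-6-(methoxymethoxy)-4-methylphenoxy]prop-2-ynoate F9, an isolable push-pull alkyne, and i-Bu2AlH (CH2Cl2, −78 °C) reduces the ester to propargylic alcohol 10.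

Step 16. Cleavage of the aryl MOM ether may stay incomplete at an acidity that the benzylic carbinol tolerates, and forcing the acid may ionise the benzylic C–O bond and erode the configuration. The fallback sets out from 28 and comes back at 29; it replaces Brønsted acid hydrolysis by silyl triflate activation followed by fluoride. Me3SiOTf/2,2'-bipyridyl (CH2Cl2, 0 °C) and then water cleave the aryl MOM ether and the dioxolane through silyl and pyridinium intermediates to give 3-[(1S)-1-(tert-butyldimethylsilyloxy)-3-methylbutyl]-6-(2-formyl-6-hydroxy-4-methylphenoxy)-2-methoxybenzoic acid F10, and HF·pyridine (THF, 0 °C → rt) removes the silyl ether to give 29.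

Further compounds
F1 | step 12 | 1-methoxy-4-[(prop-2-yn-1-yloxy)methyl]benzene | COc1ccc(COCC#C)cc1
F2 | step 12 | 1-methoxy-4-{[3-(triisopropylsilyloxy)prop-2-yn-1-yl]oxymethyl}benzene | COc1ccc(COCC#CO[Si](C(C)C)(C(C)C)C(C)C)cc1
F3 | step 12 | 6-[(1S)-1-(tert-butyldimethylsilyloxy)-3-methylbutyl]-2-[(4-methoxybenzyloxy)methyl]-3-(triisopropylsilyloxy)phenol | Oc1c([C@@H](O[Si](C)(C)C(C)(C)C)CC(C)C)ccc(O[Si](C(C)C)(C(C)C)C(C)C)c1COCc1ccc(OC)cc1
F4 | step 12 | tert-butyl{(1S)-1-[2-methoxy-3-[(4-methoxybenzyloxy)methyl]-4-(triisopropylsilyloxy)phenyl]-3-methylbutoxy}dimethylsilane | COc1c([C@@H](O[Si](C)(C)C(C)(C)C)CC(C)C)ccc(O[Si](C(C)C)(C(C)C)C(C)C)c1COCc1ccc(OC)cc1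
F5 | step 12 | 3-methoxy-4-[(1S)-1-(tert-butyldimethylsilyloxy)-3-methylbutyl]-2-[(4-methoxybenzyloxy)methyl]phenol | COc1c([C@@H](O[Si](C)(C)C(C)(C)C)CC(C)C)ccc(O)c1COCc1ccc(OC)cc1
F6 | step 12 | 1-fluoro-2-(methoxymethoxy)-4-methylbenzene | COCOc1cc(C)ccc1F
F7 | step 12 | 2-fluoro-3-(methoxymethoxy)-5-methylbenzaldehyde | COCOc1cc(C)cc(C=O)c1F
F8 | step 12 | 2-{4-[(1S)-1-(tert-butyldimethylsilyloxy)-3-methylbutyl]-3-methoxy-2-[(4-methoxybenzyloxy)methyl]phenoxy}-3-(methoxymethoxy)-5-methylbenzaldehyde | COc1c([C@@H](O[Si](C)(C)C(C)(C)C)CC(C)C)ccc(Oc2c(OCOC)cc(C)cc2C=O)c1COCc1ccc(OC)cc1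
F9 | step 5 | methyl 3-[2-(1,3-dioxolan-2-yl)-6-(methoxymethoxy)-4-methylphenoxy]prop-2-ynoate | COCOc1cc(C)cc(C2OCCO2)c1OC#CC(=O)OC
F10 | step 16 | 3-[(1S)-1-(tert-butyldimethylsilyloxy)-3-methylbutyl]-6-(2-formyl-6-hydroxy-4-methylphenoxy)-2-methoxybenzoic acid | COc1c([C@@H](O[Si](C)(C)C(C)(C)C)CC(C)C)ccc(Oc2c(O)cc(C)cc2C=O)c1C(=O)O
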